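**Strategy**

The eleven-membered ring is closed between the ester-bearing carbinol carbon and the neighbouring quaternary CMe2 carbon. The feature exploited is that this CMe2 carbon is the allylic terminus of the ring's E-CH=CH–C(=CH2) unit: carbinol, quaternary centre and conjugated exo-methylene diene together are the product pattern of an ε-selective Hosomi–Sakurai pentadienylation. An acyclic aldehyde ending in Me3SiCH2–C(R)=CH–CH=CMe2 is therefore cyclised with BF3·OEt2, which in one operation should form the ring, the quaternary carbon, the E ring alkene and the exocyclic methylene. The carbinol configuration is then set as R by oxidation and CBS reduction, and the vanillate is attached last.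

Key step: step 5

Remark: pent-4-ynal is taken as a catalogue compound; in the Why lines the ring atoms carry humulane numbers (C10 carbinol carbon, C11 CMe2, C1=C2 ring E-alkene, C3 ring carbon bearing the exocyclic C15H2, C6=C7 trisubstituted ring alkene).

**Route**

Step 1
Reactants: 1 pent-4-ynal; 2 isopropenylmagnesium bromide
Product: 3 rac-2-methylhept-1-en-6-yn-3-ol
Conditions: THF, −78 → 0 °C; then H2O
Reagents that add atoms: none
Why: Grignard 1,2-addition to the aldehyde, which at low temperature should outrun deprotonation of the alkyne C–H; the carbinol centre is deliberately racemic because step 2 destroys it.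

Step 2
Reactants: 3 rac-2-methylhept-1-en-6-yn-3-ol
Product: 6 ethyl (4E)-4-methylnon-4-en-8-ynoate, via mixed orthoester 4 (not isolated), via ketene acetal 5 (not isolated)
Conditions: MeC(OEt)3 (excess), EtCO2H (cat.), 140 °C, EtOH distilled off
Reagents that add atoms: triethyl orthoacetate CC(OCC)(OCC)OCC
Why: Johnson–Claisen rearrangement through a chair transition state with the butynyl chain equatorial, which should set the E geometry of the trisubstituted alkene (the later C6=C7 bond) and add the two-carbon ester arm.

Step 3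
Reactants: 6 ethyl (4E)-4-methylnon-4-en-8-ynoate; 7 (trimethylsilyl)methylmagnesium chloride; 8 1-bromo-2-methylprop-1-ene
Product: 12 ethyl (4E,8Z)-4,11-dimethyl-8-[(trimethylsilyl)methyl]dodeca-4,8,10-trienoate, via silylmethylcopper 9 (not isolated), via alkenylcopper 10 (not isolated), via alkenylzinc bromide 11 (not isolated)
Conditions: 7, CuBr·SMe2, Et2O/Me2S, −40 °C; add 6, −40 → 0 °C; then ZnBr2, 8, Pd(PPh3)4 (5 mol %), THF, rt
Reagents that add atoms: none
Why: syn-carbocupration of the terminal alkyne (silylmethyl to the internal carbon, copper to the terminal carbon) followed by transmetalation to zinc and Negishi coupling with retention should give the 1-(silylmethyl)-1,3-diene in one flask; organocopper and organozinc species should not attack the ethyl ester at these temperatures.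

Step 4
Reactants: 12 ethyl (4E,8Z)-4,11-dimethyl-8-[(trimethylsilyl)methyl]dodeca-4,8,10-trienoate
Product: 13 (4E,8Z)-4,11-dimethyl-8-[(trimethylsilyl)methyl]dodeca-4,8,10-trienal
Conditions: DIBAL-H (1.1 equiv), CH2Cl2, −78 °C; MeOH, then aq. Rochelle salt
Reagents that add atoms: none
Why: DIBAL-H partial reduction of the ester, whose aluminium hemiacetal should survive at −78 °C and release the aldehyde only on work-up; the allylic silane and the alkenes are inert to the hydride.

Step 5
Reactants: 13 (4E,8Z)-4,11-dimethyl-8-[(trimethylsilyl)methyl]dodeca-4,8,10-trienal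
Product: 14 rac-(3E,8E)-2,2,9-trimethyl-5-methylidenecycloundeca-3,8-dien-1-ol
Conditions: BF3·OEt2 (2 equiv), CH2Cl2, −78 °C, 13 added slowly (final 1 mM); aq. NaHCO3
Reagents that add atoms: none
Why: BF3 activates the aldehyde, the ε-carbon C11 of the 1-(silylmethyl)diene attacks it (SE2″), and the resulting allyl cation, stabilised β to silicon, loses the silyl group to fluoride so that the double bonds end up at C1=C2 and C3=C15. The closest known reaction type is the ε-selective Hosomi–Sakurai pentadienylation of aldehydes, together with Lewis-acid allylmetal–aldehyde macrocyclisations. The eleven-membered ring closes by C–C bond formation exo to the carbonyl group (oxygen outside the ring) and endo to the reacting C11=C1 π bond. The new stereocentre C10 has no controlling element and should form racemic, which is corrected in steps 6 and 7. The step needs ε- over γ-attack, E geometry at C1=C2 and cyclisation over oligomerisation: the terminal carbon has the largest HOMO coefficient and γ-attack would have to build a nine-membered ring holding an E alkene, the s-trans diene conformer (s-cis is blocked by the CH2SiMe3 group cis to C1) leads to E, and slow addition at 1 mM should keep the reaction intramolecular. The C6=C7 alkene could reach the carbonyl carbon only through a 4-exo or 5-endo closure and should stay out.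

Step 6
Reactants: 14 rac-(3E,8E)-2,2,9-trimethyl-5-methylidenecycloundeca-3,8-dien-1-ol
Product: 15 (3E,8E)-2,2,9-trimethyl-5-methylidenecycloundeca-3,8-dien-1-one
Conditions: Dess–Martin periodinane, NaHCO3, CH2Cl2, 0 °C → rt
Reagents that add atoms: none
Why: Dess–Martin oxidation of a hindered secondary alcohol under buffered conditions; the α-carbon C11 is quaternary, so the β,γ-unsaturated ketone cannot enolise toward C11 or isomerise into conjugation.

Step 7
Reactants: 15 (3E,8E)-2,2,9-trimethyl-5-methylidenecycloundeca-3,8-dien-1-one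
Product: 16 (1R,3E,8E)-2,2,9-trimethyl-5-methylidenecycloundeca-3,8-dien-1-ol
Conditions: (S)-Me-CBS (0.5 equiv), catecholborane (2 equiv), toluene, −78 → −20 °C; MeOH, then aq. work-up
Reagents that add atoms: none
Why: Corey–Bakshi–Shibata reduction, in which the ketone binds to the (S)-oxazaborolidine with its large quaternary C11 side away from the catalyst, so hydride should reach the face that gives the R carbinol (the sense known for tert-alkyl and aryl ketones); catecholborane should leave the alkenes untouched at low temperature.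

Step 8
Reactants: 16 (1R,3E,8E)-2,2,9-trimethyl-5-methylidenecycloundeca-3,8-dien-1-ol; 17 4-acetoxy-3-methoxybenzoic acid
Product: 20 (1R,3E,8E)-2,2,9-trimethyl-5-methylidenecycloundeca-3,8-dien-1-yl 4-hydroxy-3-methoxybenzoate, via acid chloride 18 (not isolated), via acetate ester 19 (not isolated)
Conditions: 17, (COCl)2, DMF (cat.), CH2Cl2, rt, evaporate; then 16, pyridine, DMAP, CH2Cl2, 40 °C; then pyrrolidine, 0 °C → rt
Reagents that add atoms: none
Why: DMAP-catalysed acylation of the hindered alcohol by the aroyl chloride with retention at C10 (the C–O bond is not touched), followed by aminolysis of the phenyl acetate, which should be far more reactive toward pyrrolidine than the hindered alkyl benzoate.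

**Compound list**

1 | pent-4-ynal | C#CCCC=O | starting material
2 | isopropenylmagnesium bromide | C=C(C)[Mg]Br | starting material
3 | rac-2-methylhept-1-en-6-yn-3-ol | C=C(C)C(O)CCC#C | intermediate
4 | 3-(1,1-diethoxyethoxy)-2-methylhept-1-en-6-yne (mixed orthoester) | C=C(C)C(CCC#C)OC(C)(OCC)OCC | intermediate
5 | 3-[(1-ethoxyethenyl)oxy]-2-methylhept-1-en-6-yne (ketene acetal) | C=C(C)C(CCC#C)OC(=C)OCC | intermediate
6 | ethyl (4E)-4-methylnon-4-en-8-ynoate | CCOC(=O)CC/C(C)=C/CCC#C | intermediate
7 | (trimethylsilyl)methylmagnesium chloride | C[Si](C)(C)C[Mg]Cl | starting material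
8 | 1-bromo-2-methylprop-1-ene | CC(C)=CBr | starting material
9 | (trimethylsilyl)methylcopper | C[Si](C)(C)C[Cu] | intermediate
10 | ethyl (4E,8Z)-9-cuprio-4-methyl-8-[(trimethylsilyl)methyl]nona-4,8-dienoate (alkenylcopper) | CCOC(=O)CC/C(C)=C/CC/C(C[Si](C)(C)C)=C/[Cu] | intermediate
11 | ethyl (4E,8Z)-9-(bromozincio)-4-methyl-8-[(trimethylsilyl)methyl]nona-4,8-dienoate (alkenylzinc bromide) | CCOC(=O)CC/C(C)=C/CC/C(C[Si](C)(C)C)=C/[Zn]Br | intermediate
12 | ethyl (4E,8Z)-4,11-dimethyl-8-[(trimethylsilyl)methyl]dodeca-4,8,10-trienoate | CCOC(=O)CC/C(C)=C/CC/C(C[Si](C)(C)C)=C/C=C(C)C | intermediate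
13 | (4E,8Z)-4,11-dimethyl-8-[(trimethylsilyl)methyl]dodeca-4,8,10-trienal | O=CCC/C(C)=C/CC/C(C[Si](C)(C)C)=C/C=C(C)C | intermediate
14 | rac-(3E,8E)-2,2,9-trimethyl-5-methylidenecycloundeca-3,8-dien-1-ol | C=C1/C=C/C(C)(C)C(O)CC/C(C)=C/CC1 | intermediate
15 | (3E,8E)-2,2,9-trimethyl-5-methylidenecycloundeca-3,8-dien-1-one | C=C1/C=C/C(C)(C)C(=O)CC/C(C)=C/CC1 | intermediate
16 | (1R,3E,8E)-2,2,9-trimethyl-5-methylidenecycloundeca-3,8-dien-1-ol | C=C1/C=C/C(C)(C)[C@H](O)CC/C(C)=C/CC1 | intermediate
17 | 4-acetoxy-3-methoxybenzoic acid | CC(=O)Oc1ccc(C(=O)O)cc1OC | starting material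
18 | 4-acetoxy-3-methoxybenzoyl chloride | CC(=O)Oc1ccc(C(=O)Cl)cc1OC | intermediate
19 | (1R,3E,8E)-2,2,9-trimethyl-5-methylidenecycloundeca-3,8-dien-1-yl 4-acetoxy-3-methoxybenzoate | C=C1/C=C/C(C)(C)[C@H](OC(=O)c2ccc(OC(C)=O)c(OC)c2)CC/C(C)=C/CC1 | intermediate
20 | (1R,3E,8E)-2,2,9-trimethyl-5-methylidenecycloundeca-3,8-dien-1-yl 4-hydroxy-3-methoxybenzoate | C=C1/C=C/C(C)(C)[C@H](OC(=O)c2ccc(O)c(OC)c2)CC/C(C)=C/CC1 | target

**Count**

Total step count: 8. Longest linear sequence: 8 steps (1 → 20).

**Steps most likely to fail**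

1. Step 5. What may go wrong: bond formation through the internal γ-carbon C2 instead of the ε-carbon, a carbonyl-ene or Prins reaction of the C6=C7 alkene with the activated aldehyde, protodesilylation, or oligomerisation because ring closure is slow. Fallback: setting out from aldehyde 13, acetalisation with (2R,4R)-pentane-2,4-diol (PPTS, MgSO4, CH2Cl2) would give the dioxane acetal (4R,6R)-4,6-dimethyl-2-[(3E,7Z)-3,10-dimethyl-7-[(trimethylsilyl)methyl]undeca-3,7,9-trien-1-yl]-1,3-dioxane F1. TiCl4 in CH2Cl2 at −78 °C under high dilution should ionise the C–O bond next to the axial methyl group to a more electrophilic oxocarbenium ion, which the silane terminus attacks with inversion (the chiral 2,4-pentanediol acetal allylation with allylsilanes). This should give the hydroxy ether (2R,4R)-4-{[(1R,3E,8E)-2,2,9-trimethyl-5-methylidenecycloundeca-3,8-dien-1-yl]oxy}pentan-2-ol F2, with the ring and the R carbinol centre formed together. Swern oxidation to the β-alkoxy ketone (4R)-4-{[(1R,3E,8E)-2,2,9-trimethyl-5-methylidenecycloundeca-3,8-dien-1-yl]oxy}pentan-2-one F3 and β-elimination (K2CO3, MeOH) would release alcohol 16, where the route is rejoined; steps 6 and 7 then fall away.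

2. Step 3. What may go wrong: sluggish or incomplete addition of the α-silyl organocopper to the unactivated alkyne, attack of residual Grignard reagent on the ester, or homocoupling in the palladium stage. Fallback: setting out from alkyne 6, copper-catalysed borylative alkylation (B2pin2, ICH2SiMe3, CuCl/Xantphos, NaOtBu, THF; syn addition with boron at the terminal carbon) would give the alkenylboronate ethyl (4E,8Z)-4-methyl-9-(4,4,5,5-tetramethyl-1,3,2-dioxaborolan-2-yl)-8-[(trimethylsilyl)methyl]nona-4,8-dienoate F4. Suzuki–Miyaura coupling with bromide 8 (Pd(dppf)Cl2, K3PO4, aqueous THF) would return to ester 12.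

3. Step 7. What may go wrong: poor facial discrimination because both flanks of the ketone are ring carbons of a conformationally mobile macrocycle, or slow reduction of the hindered carbonyl with competing hydroboration. Fallback: setting out from racemic alcohol 14 (step 6 omitted), acylation with (S)-O-methylmandelic acid (DCC, DMAP, CH2Cl2) would give the diastereomeric esters (1R,3E,8E)-2,2,9-trimethyl-5-methylidenecycloundeca-3,8-dien-1-yl (2S)-2-methoxy-2-phenylacetate F5 and (1S,3E,8E)-2,2,9-trimethyl-5-methylidenecycloundeca-3,8-dien-1-yl (2S)-2-methoxy-2-phenylacetate F6, to be separated by chromatography. Reductive cleavage of F5 (LiAlH4, Et2O, 0 °C) would return to alcohol 16.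

**Further compounds**

F1 | step 5 | (4R,6R)-4,6-dimethyl-2-[(3E,7Z)-3,10-dimethyl-7-[(trimethylsilyl)methyl]undeca-3,7,9-trien-1-yl]-1,3-dioxane | C[C@@H]1C[C@@H](C)OC(CC/C(C)=C/CC/C(C[Si](C)(C)C)=C/C=C(C)C)O1
F2 | step 5 | (2R,4R)-4-{[(1R,3E,8E)-2,2,9-trimethyl-5-methylidenecycloundeca-3,8-dien-1-yl]oxy}pentan-2-ol | C=C1/C=C/C(C)(C)[C@H](O[C@H](C)C[C@@H](C)O)CC/C(C)=C/CC1
F3 | step 5 | (4R)-4-{[(1R,3E,8E)-2,2,9-trimethyl-5-methylidenecycloundeca-3,8-dien-1-yl]oxy}pentan-2-one | C=C1/C=C/C(C)(C)[C@H](O[C@H](C)CC(C)=O)CC/C(C)=C/CC1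
F4 | step 3 | ethyl (4E,8Z)-4-methyl-9-(4,4,5,5-tetramethyl-1,3,2-dioxaborolan-2-yl)-8-[(trimethylsilyl)methyl]nona-4,8-dienoate | CCOC(=O)CC/C(C)=C/CC/C(C[Si](C)(C)C)=C/B1OC(C)(C)C(C)(C)O1
F5 | step 7 | (1R,3E,8E)-2,2,9-trimethyl-5-methylidenecycloundeca-3,8-dien-1-yl (2S)-2-methoxy-2-phenylacetate | C=C1/C=C/C(C)(C)[C@H](OC(=O)[C@@H](OC)c2ccccc2)CC/C(C)=C/CC1
F6 | step 7 | (1S,3E,8E)-2,2,9-trimethyl-5-methylidenecycloundeca-3,8-dien-1-yl (2S)-2-methoxy-2-phenylacetate | C=C1/C=C/C(C)(C)[C@@H](OC(=O)[C@@H](OC)c2ccccc2)CC/C(C)=C/CC1
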